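**Plan**

- Retrosynthesis: after unmasking the four hydroxyls, ring A is cut at C4a–C5 and C8–C8a (flavone numbering). This leads back, through a hydroaromatic adduct with an angular ester at C4a, to a ring B–ring C 4-pyranone 3-carboxylate and a 2,3-bis(silyloxy)butadiene. The pyranone is cut at C2–C3, C4a–C8a and O1–C8a into an aroyl chloride, a 4-alkoxyacetoacetate and one formamide acetal carbon.
- Enabling feature: in ring A the oxygens on C6 and C7 are on adjacent carbons flanked by C5–H and C8–H. C5–C6(O)–C7(O)–C8 is therefore a 2,3-dioxygenated butadiene, and C4a=C8a of ring C is its dienophile.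
- Forward order: ring B is protected (MOM on O4', prenyl on O3') and oxidised to the acid. Ring C is built as a monocyclic pyranone. Ring A is annulated by the Diels–Alder reaction and aromatised (deallylative decarboxylation, DDQ). Fluoride and dilute acid then free the hydroxyls.
- Stereochemistry: the target has no stereocentre. The two centres of the cycloadduct (C4a, C8a, cis by suprafacial addition) are racemic and vanish on aromatisation.

Key step: step 9

Remark: flavone numbering (O1, C2, C3, C4, C4a, C5–C8, C8a) is used for all ring C and ring A atoms, also in the monocyclic pyranone. Ar = 4-(methoxymethoxy)-3-(3-methylbut-2-enyloxy)phenyl; MOM = methoxymethyl; TBS = tert-butyldimethylsilyl. Because the target is achiral, the cycloadduct and its decarboxylation product are assumed to be carried as racemates (one enantiomer drawn). The enamine geometry of 10 and the labile centre of 12 are drawn as one isomer and are of no consequence.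

**Route**

Step 1
Reactants: 1 3,4-dihydroxybenzaldehyde
Product: 2 3-hydroxy-4-(methoxymethoxy)benzaldehyde
Conditions: MOMCl (1.05 equiv), K2CO3 (1.1 equiv), acetone, 0 °C → rt
Reagents that add atoms: chloromethyl methyl ether, COCCl
Why: Williamson-type O-alkylation in which the 4-hydroxyl, para to the formyl group and therefore the more acidic phenol, is the one deprotonated by a single equivalent of K2CO3 and alkylated, leaving the 3-hydroxyl free.

Step 2
Reactants: 2 3-hydroxy-4-(methoxymethoxy)benzaldehyde; 3 prenyl bromide (1-bromo-3-methylbut-2-ene)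
Product: 4 4-(methoxymethoxy)-3-(3-methylbut-2-enyloxy)benzaldehyde
Conditions: K2CO3, DMF, rt
Reagents that add atoms: none
Why: Williamson ether synthesis in which the remaining phenoxide displaces bromide at the primary allylic CH2 (SN2), giving the O-prenyl ether under conditions too mild for C-alkylation.

Step 3
Reactants: 4 4-(methoxymethoxy)-3-(3-methylbut-2-enyloxy)benzaldehyde
Product: 5 4-(methoxymethoxy)-3-(3-methylbut-2-enyloxy)benzoic acid
Conditions: NaClO2, NaH2PO4, 2-methylbut-2-ene (excess), t-BuOH/H2O, rt
Reagents that add atoms: sodium chlorite, [Na+].[O-]Cl=O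
Why: Pinnick oxidation converts the aldehyde to the acid near pH 4, where the MOM acetal and the prenyl ether are stable, while the excess 2-methylbut-2-ene intercepts the hypochlorous acid that could otherwise attack the prenyl alkene.

Step 4
Reactants: 6 methyl glycolate
Product: 7 methyl 2-(methoxymethoxy)acetate
Conditions: MOMCl, i-Pr2NEt, CH2Cl2, 0 °C → rt
Reagents that add atoms: chloromethyl methyl ether, COCCl
Why: standard MOM protection of a primary alcohol (Williamson-type alkylation with a hindered amine base), which introduces the future C3 oxygen already masked.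

Step 5
Reactants: 7 methyl 2-(methoxymethoxy)acetate; 8 allyl acetate
Product: 9 allyl 4-(methoxymethoxy)-3-oxobutanoate
Conditions: 8 (2.2 equiv), LiN(iPr)2 (2.2 equiv), THF, −78 °C; then 7, −78 → −40 °C; AcOH quench
Reagents that add atoms: none
Why: crossed Claisen condensation in which the preformed lithium enolate of allyl acetate (two equivalents, the second consumed in deprotonating the product) attacks the α-alkoxy-activated methyl ester and expels methoxide, the cold enolate being acylated before it can rearrange.

Step 6
Reactants: 9 allyl 4-(methoxymethoxy)-3-oxobutanoate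
Product: 10 allyl 2-[(dimethylamino)methylidene]-4-(methoxymethoxy)-3-oxobutanoate
Conditions: Me2NCH(OMe)2 (1.2 equiv), PhMe, rt
Reagents that add atoms: N,N-dimethylformamide dimethyl acetal, COC(OC)N(C)C
Why: enaminone formation by condensation of the amide acetal at the doubly activated methylene between ketone and ester, which needs neither acid nor base and so leaves the MOM acetal and the allyl ester untouched; the new carbon becomes C8a.

Step 7
Reactants: 5 4-(methoxymethoxy)-3-(3-methylbut-2-enyloxy)benzoic acid; 10 allyl 2-[(dimethylamino)methylidene]-4-(methoxymethoxy)-3-oxobutanoate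
Product: 13 allyl 5-(methoxymethoxy)-6-[4-(methoxymethoxy)-3-(3-methylbut-2-enyloxy)phenyl]-4-oxo-4H-pyran-3-carboxylate, via aroyl chloride 11 (not isolated), via acylated enaminone 12 (not isolated)
Conditions: 5, Me2C=C(Cl)NMe2 (1.1 equiv), CH2Cl2, 0 °C → rt; 10, LiN(SiMe3)2 (2.1 equiv), THF, −78 °C, then 11; then AcOH, rt → 50 °C
Reagents that add atoms: none
Why: the α-chloroenamine makes the acid chloride without HCl and so spares the MOM ether, the lithium enolate at the only enolisable carbon of 10 (the future C3) is C-acylated by 11 in a Claisen-type acylation, and under mild acid the aryl-ketone enol oxygen of 12 adds to the enaminone carbon and expels dimethylamine (addition–elimination cyclocondensation), the established way to 3-alkoxy-4-oxopyran carboxylates from such enaminones.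

Step 8
Reactants: 14 2,3-butanedione
Product: 15 2,3-bis(tert-butyldimethylsilyloxy)buta-1,3-diene
Conditions: TBSOTf (2.2 equiv), Et3N (2.6 equiv), CH2Cl2, 0 °C → rt
Reagents that add atoms: tert-butyldimethylsilyl trifluoromethanesulfonate, CC(C)(C)[Si](C)(C)OS(=O)(=O)C(F)(F)F
Why: double enol silylation (soft enolisation) of the 1,2-diketone with a silyl triflate and an amine base gives the symmetrical 2,3-bis(silyloxy)diene directly.

Step 9
Reactants: 13 allyl 5-(methoxymethoxy)-6-Ar-4-oxo-4H-pyran-3-carboxylate; 15 2,3-bis(tert-butyldimethylsilyloxy)buta-1,3-diene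
Product: 16 allyl 6,7-bis(tert-butyldimethylsilyloxy)-3-(methoxymethoxy)-2-Ar-4-oxo-5,8-dihydro-4H-chromene-4a(8aH)-carboxylate (cis-fused: ester at C4a and H at C8a on the same face; racemic)
Conditions: 15 (4 equiv), BHT (cat.), PhMe, 130 °C, sealed tube
Reagents that add atoms: none
Why: A thermal, concerted, suprafacial normal-electron-demand Diels–Alder reaction: the electron-rich diene 15 adds to C4a=C8a of 13, the only alkene of the pyranone that is an alkylidene β-keto ester (C4 ketone plus C4a ester), forming C4a–C5 and C8–C8a. The closest known reaction type is the cycloaddition of silyloxydienes to 4-pyranones and chromones activated by a 3-alkoxycarbonyl or 3-cyano group. Ring A closes by an intermolecular [4+2] annulation in which both of its new bonds are made in the same step, four carbons coming from the diene and two (C4a, C8a) from ring C. The new stereocentres C4a and C8a are set relative to each other by the suprafacial addition to a ring alkene, which forces the ester and the C8a hydrogen cis; no facial control is needed because the adduct is racemic and both centres are destroyed on aromatisation. The step needs site selectivity for C4a=C8a over the C2=C3 enol ether (tetrasubstituted, donor-substituted), the prenyl alkene and the allyl ester alkene (both unactivated), which the double carbonyl activation secures, and it needs no regiocontrol because the symmetrical diene places its two oxygens at C6 and C7 whichever way it adds. The quaternary C4a of the adduct cannot enolise, so ring C should not open by β-elimination at this temperature, which is also well below that of an aryl prenyl ether Claisen rearrangement.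

Step 10
Reactants: 16 cis-fused cycloadduct (allyl ester)
Product: 17 6,7-bis(tert-butyldimethylsilyloxy)-3-(methoxymethoxy)-2-Ar-4a,5,8,8a-tetrahydro-4H-chromen-4-one (cis-fused isomer drawn, racemic; the C4a epimer serves equally)
Conditions: Pd(OAc)2 (5 mol %), PPh3 (20 mol %), HCO2H (2 equiv), Et3N (2.5 equiv), THF, rt
Reagents that add atoms: none
Why: palladium-catalysed deallylative decarboxylation (Tsuji–Trost-type ionisation with formate as hydride donor), in which zerovalent palladium formed from Pd(OAc)2 and PPh3 ionises the allyl ester far faster than the trisubstituted aryl prenyl ether, the β-keto carboxylate loses CO2 at room temperature and the enolate is protonated at C4a, all under near-neutral conditions that the silyl enol ethers and MOM acetals tolerate.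

Step 11
Reactants: 17 tetrahydrochromenone
Product: 18 6,7-bis(tert-butyldimethylsilyloxy)-3-(methoxymethoxy)-2-Ar-4H-chromen-4-one
Conditions: DDQ (2.2 equiv), PhMe, 0 °C → rt
Reagents that add atoms: none
Why: DDQ dehydrogenation, in which hydride abstraction from the allylic C5/C8 positions of the electron-rich enediol bis(silyl ether) followed by proton loss, twice over, is driven by formation of the benzenoid ring of the chromone and should outpace any reaction of DDQ with the aryl prenyl ether, the hydroquinone precipitating from toluene.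

Step 12
Reactants: 18 6,7-bis(silyloxy)flavone
Product: 19 6,7-dihydroxy-3-(methoxymethoxy)-2-Ar-4H-chromen-4-one
Conditions: Bu4NF (2.2 equiv), AcOH (2.2 equiv), THF, 0 °C
Reagents that add atoms: none
Why: fluoride-mediated cleavage of the two aryl silyl ethers (strong Si–F bond, phenoxide leaving groups) is fast at 0 °C, and the acetic acid buffer keeps the catechol protonated so that it is not air-oxidised.

Step 13
Reactants: 19 6,7-dihydroxy-3-(methoxymethoxy)-2-Ar-4H-chromen-4-one
Product: 20 3,6,7-trihydroxy-2-[4-hydroxy-3-(3-methylbut-2-enyloxy)phenyl]-4H-chromen-4-one (CNP0086069.0)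
Conditions: HCl (1.25 M in MeOH), THF, 0 °C → rt, under N2
Reagents that add atoms: none
Why: acid-catalysed transacetalisation of the two MOM ethers to methanol (acetal cleavage through the oxocarbenium ion) proceeds with dilute HCl at room temperature, conditions under which the aryl prenyl ether, which needs stronger acid or heat to ionise, should survive.

**Compound list**

1 | 3,4-dihydroxybenzaldehyde | O=Cc1ccc(O)c(O)c1 | starting material
2 | 3-hydroxy-4-(methoxymethoxy)benzaldehyde | COCOc1ccc(C=O)cc1O | intermediate
3 | prenyl bromide (1-bromo-3-methylbut-2-ene) | CC(C)=CCBr | starting material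
4 | 4-(methoxymethoxy)-3-(3-methylbut-2-enyloxy)benzaldehyde | COCOc1ccc(C=O)cc1OCC=C(C)C | intermediate
5 | 4-(methoxymethoxy)-3-(3-methylbut-2-enyloxy)benzoic acid | COCOc1ccc(C(=O)O)cc1OCC=C(C)C | intermediate
6 | methyl glycolate | COC(=O)CO | starting material
7 | methyl 2-(methoxymethoxy)acetate | COCOCC(=O)OC | intermediate
8 | allyl acetate (prop-2-enyl acetate) | CC(=O)OCC=C | starting material
9 | allyl 4-(methoxymethoxy)-3-oxobutanoate | C=CCOC(=O)CC(=O)COCOC | intermediate
10 | allyl 2-[(dimethylamino)methylidene]-4-(methoxymethoxy)-3-oxobutanoate (E/Z mixture acceptable, Z drawn) | C=CCOC(=O)/C(=C\N(C)C)C(=O)COCOC | intermediate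
11 | 4-(methoxymethoxy)-3-(3-methylbut-2-enyloxy)benzoyl chloride | COCOc1ccc(C(=O)Cl)cc1OCC=C(C)C | intermediate
12 | allyl 2-[(dimethylamino)methylidene]-4-(methoxymethoxy)-5-[4-(methoxymethoxy)-3-(3-methylbut-2-enyloxy)phenyl]-3,5-dioxopentanoate (racemic, enolisable centre; one isomer drawn) | C=CCOC(=O)/C(=C\N(C)C)C(=O)[C@@H](OCOC)C(=O)c1ccc(OCOC)c(OCC=C(C)C)c1 | intermediate
13 | allyl 5-(methoxymethoxy)-6-[4-(methoxymethoxy)-3-(3-methylbut-2-enyloxy)phenyl]-4-oxo-4H-pyran-3-carboxylate (pyranone C2, C3, C5, C6 = flavone C8a, C4a, C3, C2) | C=CCOC(=O)c1coc(-c2ccc(OCOC)c(OCC=C(C)C)c2)c(OCOC)c1=O | intermediate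
14 | 2,3-butanedione | CC(=O)C(C)=O | starting material
15 | 2,3-bis(tert-butyldimethylsilyloxy)buta-1,3-diene | C=C(O[Si](C)(C)C(C)(C)C)C(=C)O[Si](C)(C)C(C)(C)C | intermediate
16 | allyl 6,7-bis(tert-butyldimethylsilyloxy)-3-(methoxymethoxy)-2-[4-(methoxymethoxy)-3-(3-methylbut-2-enyloxy)phenyl]-4-oxo-5,8-dihydro-4H-chromene-4a(8aH)-carboxylate (cis-fused, racemic, one enantiomer drawn) | C=CCOC(=O)[C@]12CC(O[Si](C)(C)C(C)(C)C)=C(O[Si](C)(C)C(C)(C)C)C[C@H]1OC(c1ccc(OCOC)c(OCC=C(C)C)c1)=C(OCOC)C2=O | intermediate
17 | 6,7-bis(tert-butyldimethylsilyloxy)-3-(methoxymethoxy)-2-[4-(methoxymethoxy)-3-(3-methylbut-2-enyloxy)phenyl]-4a,5,8,8a-tetrahydro-4H-chromen-4-one (cis-fused drawn, racemic) | [C@H]12CC(O[Si](C)(C)C(C)(C)C)=C(O[Si](C)(C)C(C)(C)C)C[C@H]1OC(c1ccc(OCOC)c(OCC=C(C)C)c1)=C(OCOC)C2=O | intermediate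
18 | 6,7-bis(tert-butyldimethylsilyloxy)-3-(methoxymethoxy)-2-[4-(methoxymethoxy)-3-(3-methylbut-2-enyloxy)phenyl]-4H-chromen-4-one | COCOc1ccc(-c2oc3cc(O[Si](C)(C)C(C)(C)C)c(O[Si](C)(C)C(C)(C)C)cc3c(=O)c2OCOC)cc1OCC=C(C)C | intermediate
19 | 6,7-dihydroxy-3-(methoxymethoxy)-2-[4-(methoxymethoxy)-3-(3-methylbut-2-enyloxy)phenyl]-4H-chromen-4-one | COCOc1ccc(-c2oc3cc(O)c(O)cc3c(=O)c2OCOC)cc1OCC=C(C)C | intermediate
20 | 3,6,7-trihydroxy-2-[4-hydroxy-3-(3-methylbut-2-enyloxy)phenyl]-4H-chromen-4-one | CC(C)=CCOc1cc(-c2oc3cc(O)c(O)cc3c(=O)c2O)ccc1O | target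

**Step count**

Total: 13 steps. Longest linear sequence: 9 steps (steps 1, 2, 3, 7, 9, 10, 11, 12, 13 from 3,4-dihydroxybenzaldehyde; equally steps 4, 5, 6, 7, 9–13 from methyl glycolate).

**Steps most likely to fail, with fallbacks**

Step 9. The pyranone alkene, stabilised by the partial aromaticity of the 4-pyranone, may react too slowly with a diene that is only moderately activated. Thermal desilylation or oligomerisation of the diene, or a stepwise Mukaiyama–Michael addition that stops after one bond, could then win. The fallback brings ring A in preformed and closes ring C oxidatively. It sets out from aldehyde 4. Commercial 1-(2,4,5-trihydroxyphenyl)ethanone is alkylated at its two non-chelated hydroxyls (MOMCl, i-Pr2NEt, CH2Cl2) to 1-[2-hydroxy-4,5-bis(methoxymethoxy)phenyl]ethanone F1. Claisen–Schmidt condensation of F1 with 4 (KOH, EtOH, rt) should give (E)-1-[2-hydroxy-4,5-bis(methoxymethoxy)phenyl]-3-[4-(methoxymethoxy)-3-(3-methylbut-2-enyloxy)phenyl]prop-2-en-1-one F2. Algar–Flynn–Oyamada oxidation (H2O2, NaOH, MeOH, 0 °C → rt) closes ring C to 3-hydroxy-6,7-bis(methoxymethoxy)-2-[4-(methoxymethoxy)-3-(3-methylbut-2-enyloxy)phenyl]-4H-chromen-4-one F3. Dilute HCl in MeOH as in step 13 removes the three MOM groups, and the sequence comes back to the route at target 20.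

Step 11. Two successive dehydrogenations are asked of DDQ in the presence of an aryl prenyl ether. Hydride abstraction at the prenyl CH2, or acid-induced loss of a silyl enol ether before the ring is oxidised, could erode the material. The fallback sets out from cycloadduct 16 and replaces steps 10 and 11. Pd(OAc)2 (cat.) and PPh3 (cat.) in MeCN at 80 °C effect decarboxylation–dehydrogenation of the allyl β-keto ester (palladium enolate, then β-hydride elimination towards C8a). This should give 6,7-bis(tert-butyldimethylsilyloxy)-3-(methoxymethoxy)-2-[4-(methoxymethoxy)-3-(3-methylbut-2-enyloxy)phenyl]-5,8-dihydro-4H-chromen-4-one F4. The remaining 1,4-cyclohexadiene is aromatised with MnO2 in CH2Cl2 (or air), oxidants too mild to touch the prenyl ether, and the route is rejoined at 18.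

Step 7. The ambident enolate of 10 may be O-acylated or acylated twice by the acid chloride, and the MOM acetal may be partly lost during the acid-promoted ring closure. The fallback sets out from aldehyde 4 and enaminone 10. The lithium enolate of 10 (LiN(SiMe3)2, THF, −78 °C) adds to 4 in an aldol reaction to give allyl 2-[(dimethylamino)methylidene]-5-hydroxy-4-(methoxymethoxy)-5-[4-(methoxymethoxy)-3-(3-methylbut-2-enyloxy)phenyl]-3-oxopentanoate F5 as a diastereomer mixture. Dess–Martin periodinane (NaHCO3, CH2Cl2) oxidises it to the diketone, so the route is rejoined at 12, and the acetic acid cyclisation of step 7 then gives 13.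

**Further compounds**

F1 | step 9 | 1-[2-hydroxy-4,5-bis(methoxymethoxy)phenyl]ethanone | CC(=O)c1cc(OCOC)c(OCOC)cc1O
F2 | step 9 | (E)-1-[2-hydroxy-4,5-bis(methoxymethoxy)phenyl]-3-[4-(methoxymethoxy)-3-(3-methylbut-2-enyloxy)phenyl]prop-2-en-1-one | COCOc1ccc(/C=C/C(=O)c2cc(OCOC)c(OCOC)cc2O)cc1OCC=C(C)C
F3 | step 9 | 3-hydroxy-6,7-bis(methoxymethoxy)-2-[4-(methoxymethoxy)-3-(3-methylbut-2-enyloxy)phenyl]-4H-chromen-4-one | COCOc1ccc(-c2oc3cc(OCOC)c(OCOC)cc3c(=O)c2O)cc1OCC=C(C)C
F4 | step 11 | 6,7-bis(tert-butyldimethylsilyloxy)-3-(methoxymethoxy)-2-[4-(methoxymethoxy)-3-(3-methylbut-2-enyloxy)phenyl]-5,8-dihydro-4H-chromen-4-one | O=C1C(OCOC)=C(c2ccc(OCOC)c(OCC=C(C)C)c2)OC2=C1CC(O[Si](C)(C)C(C)(C)C)=C(O[Si](C)(C)C(C)(C)C)C2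
F5 | step 7 | allyl 2-[(dimethylamino)methylidene]-5-hydroxy-4-(methoxymethoxy)-5-[4-(methoxymethoxy)-3-(3-methylbut-2-enyloxy)phenyl]-3-oxopentanoate (diastereomer mixture, one isomer drawn) | C=CCOC(=O)/C(=C\N(C)C)C(=O)[C@@H](OCOC)[C@H](O)c1ccc(OCOC)c(OCC=C(C)C)c1
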